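Ring B of this labdane is a cyclohexene that shares only the C5–C10 bond with ring A, so it is disconnected across C9–C10 and C5–C6: the C5=C10 double bond of 2,4,4-trimethylcyclohex-2-enone is the dienophile and C6–C7–C8–C9 a 1,3-diene. That diene, together with C17 and the whole C11–C16 side chain, is methyl geranate after oxidation of its terminal (E)-methyl group and methylenation. One enantioselective Diels–Alder reaction thus forms ring B, the quaternary C10 centre and the full C20 skeleton. The C7=C8 alkene it leaves is then used to introduce the C6 ketone (C5 epimerisation, 6β-alcohol) and, through a dienol ether, the 7α-oxygen and the C8=C9 bond.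

Key step: step 3

Numbering: labdane numbering (ring A = C1–C5 and C10; ring B = C5–C10; C17 on C8; C18 and C19 on C4; C20 on C10; side chain C11–C16 on C9); β is the face of the C10 methyl group.
Assumption: methyl geranate is used as the isomerically pure (2E) compound; from step 8 on the side chain is carried as the free acid, and the mixed anhydrides it forms during the two acylations are hydrolysed before isolation.

Step 1
Reactants: 1 methyl (2E)-3,7-dimethylocta-2,6-dienoate (methyl geranate)
Product: 2 methyl (2E,6E)-3,7-dimethyl-8-oxoocta-2,6-dienoate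
Conditions: SeO2 (1.2 equiv), EtOH, reflux
Reagents that add atoms: selenium dioxide, O=[Se]=O
Why: Riley allylic oxidation (ene reaction, then [2,3]-shift) attacks the electron-rich 6,7-alkene at its (E)-methyl group and runs on to the (E)-enal, while the conjugated 2,3-alkene is deactivated.

Step 2
Reactants: 2 methyl (2E,6E)-3,7-dimethyl-8-oxoocta-2,6-dienoate
Product: 3 methyl (2E,6E)-3,7-dimethylnona-2,6,8-trienoate
Conditions: Ph3PCH3Br, KN(SiMe3)2, THF, −78 to 0 °C
Reagents that add atoms: methyltriphenylphosphonium bromide, C[P+](c1ccccc1)(c1ccccc1)c1ccccc1.[Br-]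
Why: Wittig methylenation of the aldehyde (the ester is untouched) gives the 1,3-diene and keeps the (E) geometry of the future C8=C9 unit.

Step 3
Reactants: 3 methyl (2E,6E)-3,7-dimethylnona-2,6,8-trienoate; 4 2,4,4-trimethylcyclohex-2-en-1-one
Product: 5 methyl (13E)-1-oxo-5β-H,9β-H-labda-7,13-dien-15-oate (cis-fused adduct, 10β-methyl, side chain α at C9)
Conditions: (S)-1-(2-methylphenyl)-3,3-diphenyltetrahydro-1H,3H-pyrrolo[1,2-c][1,3,2]oxazaborole (0.2 equiv), AlBr3 (0.16 equiv), CH2Cl2, −40 to 0 °C
Reagents that add atoms: none
Why: The boron-bound enone 4 reacts as the 2π partner through its C5=C10 bond and the s-cis diene unit of 3 (C6=C7–C8=C9) as the 4π partner in a concerted, asynchronous [4+2] cycloaddition in which the C5–C6 bond is ahead of the C9–C10 bond; the closest known reaction type is the cationic oxazaborolidine-catalysed enantioselective Diels–Alder reaction of α-substituted enones with alkyl-substituted dienes. Ring B is the only ring closed, by intermolecular suprafacial six-membered cycloaddition onto the preformed ring A. C10 is controlled by the catalyst, whose configuration is chosen to leave open the Re face at C2 of 4 (10β-methyl); C5 follows from suprafacial addition to the ring alkene (5β-H, cis fusion, inverted in step 8); C9 follows from the endo transition state (side chain trans to the C10 methyl group) and is erased in step 9. Regioselectivity is the selectivity needed, and it is secured by the unsubstituted, more nucleophilic diene terminus C6 (opposite the alkyl-bearing C9) attacking the β-carbon C5 while the substituted terminus C9 takes the longer bond to the α-carbon C10. Chemoselectivity rests on the trisubstituted enoate of 3 being a far poorer dienophile than the Lewis-acid-bound enone.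

Step 4
Reactants: 5 methyl (13E)-1-oxo-5β-H,9β-H-labda-7,13-dien-15-oate
Product: 6 methyl (13E)-1-hydroxy-5β-H,9β-H-labda-7,13-dien-15-oate (C1 epimers, both used)
Conditions: NaBH4, MeOH, 0 °C to rt
Reagents that add atoms: none
Why: Borohydride reduces the hindered C1 ketone but not the β,β-disubstituted enoate; the new C1 carbinol centre is removed in step 6, so its configuration is irrelevant.

Step 5
Reactants: 6 methyl (13E)-1-hydroxy-5β-H,9β-H-labda-7,13-dien-15-oate
Product: 7 methyl (13E)-1-(imidazol-1-ylthiocarbonyloxy)-5β-H,9β-H-labda-7,13-dien-15-oate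
Conditions: 1,1'-thiocarbonyldiimidazole, 4-(dimethylamino)pyridine (cat.), 1,2-dichloroethane, 70 °C
Reagents that add atoms: 1,1'-thiocarbonyldiimidazole, S=C(n1ccnc1)n1ccnc1
Why: Thioacylation of the secondary alcohol gives the thiocarbonyl derivative needed for Barton–McCombie deoxygenation.

Step 6
Reactants: 7 methyl (13E)-1-(imidazol-1-ylthiocarbonyloxy)-5β-H,9β-H-labda-7,13-dien-15-oate
Product: 8 methyl (13E)-5β-H,9β-H-labda-7,13-dien-15-oate
Conditions: Bu3SnH, AIBN (cat.), toluene, 100 °C
Reagents that add atoms: none
Why: Barton–McCombie radical deoxygenation: the stannyl radical adds to C=S, the C1–O bond fragments and the secondary C1 radical is reduced by Bu3SnH faster than it can add to either alkene.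

Step 7
Reactants: 8 methyl (13E)-5β-H,9β-H-labda-7,13-dien-15-oate
Product: 9 methyl (13E)-6-oxo-5β-H,9β-H-labda-7,13-dien-15-oate
Conditions: CrO3, 3,5-dimethylpyrazole, CH2Cl2, −20 °C
Reagents that add atoms: chromium trioxide, O=[Cr](=O)=O
Why: Chromium trioxide–3,5-dimethylpyrazole allylic oxidation turns the only allylic ring methylene (C6, next to the CH= end of the trisubstituted alkene) into the ketone, as 1-methylcyclohexene-type alkenes give 3-methylcyclohex-2-enones; the electron-poor side-chain alkene is left alone.

Step 8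
Reactants: 9 methyl (13E)-6-oxo-5β-H,9β-H-labda-7,13-dien-15-oate
Product: 10 (13E)-6-oxo-9β-H-labda-7,13-dien-15-oic acid (trans-fused, 5α-H)
Conditions: LiOH, THF/MeOH/H2O, 45 °C (argon); then aq. HCl
Reagents that add atoms: lithium hydroxide, [Li+].[OH-]
Why: Saponification of the ester and, through the C5 enolate of the enone, equilibration of the ring fusion, which should favour the trans-fused 5α-H isomer (as in the 5β to 5α isomerisation of steroidal 7-en-6-ones); residual cis isomer is recycled, and C9, which may also equilibrate, is inconsequential.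

Step 9
Reactants: 10 (13E)-6-oxo-9β-H-labda-7,13-dien-15-oic acid
Product: 12 (13E)-7α-hydroxy-6-oxolabda-8,13-dien-15-oic acid, via bis-silyl dienol ether 11 (not isolated)
Conditions: t-BuMe2SiOTf, Et3N, CH2Cl2, 0 °C to rt (equilibrating); then OsO4 (0.05 equiv), N-methylmorpholine N-oxide, acetone/H2O, 0 °C
Reagents that add atoms: osmium tetroxide, O=[Os](=O)(=O)=O (oxygen carrier); N-methylmorpholine N-oxide, C[N+]1([O-])CCOCC1 (terminal oxygen source); tert-butyldimethylsilyl triflate, CC(C)(C)[Si](C)(C)OS(=O)(=O)C(F)(F)F (atoms kept only in 11)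
Why: Soft enolisation under equilibrating conditions should give the linear, more substituted (endocyclic C8=C9) silyl dienol ether, and OsO4 dihydroxylates its trisubstituted C6=C7 enol ether bond rather than the hindered tetrasubstituted C8=C9 bond, from the α face opposite the axial C10 and 4β methyl groups, so that collapse of the osmate gives the 7α-hydroxy ketone (a Rubottom-type α-hydroxylation by silyl enol ether dihydroxylation).

Step 10
Reactants: 12 (13E)-7α-hydroxy-6-oxolabda-8,13-dien-15-oic acid
Product: 14 (13E)-7α-(3-methylbutanoyloxy)-6-oxolabda-8,13-dien-15-oic acid, via mixed isovaleric anhydride 13 (not isolated)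
Conditions: (i-BuCO)2O, 4-(dimethylamino)pyridine (cat.), pyridine, CH2Cl2, 0 °C; then H2O/THF
Reagents that add atoms: 3-methylbutanoic (isovaleric) anhydride, CC(C)CC(=O)OC(=O)CC(C)C; water, O
Why: Nucleophile-catalysed acylation places the isovalerate on O7 while C6 is still a ketone, which differentiates the two ester positions by construction; the carboxyl group is acylated too, but the mixed anhydride is hydrolysed in the aqueous stage.

Step 11
Reactants: 14 (13E)-7α-(3-methylbutanoyloxy)-6-oxolabda-8,13-dien-15-oic acid
Product: 15 (13E)-6β-hydroxy-7α-(3-methylbutanoyloxy)labda-8,13-dien-15-oic acid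
Conditions: NaBH4, MeOH/THF, −30 °C
Reagents that add atoms: none
Why: Hydride adds to the C6 ketone from the α face because the β face is blocked by the syn-axial C10 and 4β methyl groups, giving the axial 6β-alcohol (as in reductions of 6-oxo drimanes and labdanes); the trans-diaxial 6β-OH and 7α-ester cannot exchange the acyl group.

Step 12
Reactants: 15 (13E)-6β-hydroxy-7α-(3-methylbutanoyloxy)labda-8,13-dien-15-oic acid
Product: 17 (13E)-6β-acetoxy-7α-(3-methylbutanoyloxy)labda-8,13-dien-15-oic acid, via mixed acetic anhydride 16 (not isolated)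
Conditions: Ac2O, 4-(dimethylamino)pyridine, Et3N, CH2Cl2, 40 °C; then H2O/THF
Reagents that add atoms: acetic anhydride, CC(=O)OC(C)=O; water, O
Why: Nucleophile-catalysed acetylation of the hindered axial 6β-alcohol; the mixed anhydride at C15 is cleaved by water to leave the free acid, which is the target.

Compound list
1 | methyl (2E)-3,7-dimethylocta-2,6-dienoate (methyl geranate) | CC(C)=CCC/C(C)=C/C(=O)OC | starting material
2 | methyl (2E,6E)-3,7-dimethyl-8-oxoocta-2,6-dienoate | O=C/C(C)=C/CC/C(C)=C/C(=O)OC | intermediate
3 | methyl (2E,6E)-3,7-dimethylnona-2,6,8-trienoate | C=C/C(C)=C/CC/C(C)=C/C(=O)OC | intermediate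
4 | 2,4,4-trimethylcyclohex-2-en-1-one | CC1=CC(C)(C)CCC1=O | starting material
5 | methyl (13E)-1-oxo-5β-H,9β-H-labda-7,13-dien-15-oate (cis-fused, 10β-methyl) | C1C=C(C)[C@@H](CC/C(C)=C/C(=O)OC)[C@@]2(C)C(=O)CCC(C)(C)[C@@H]12 | intermediate
6 | methyl (13E)-1-hydroxy-5β-H,9β-H-labda-7,13-dien-15-oate (C1 epimers, C1 left undefined) | C1C=C(C)[C@@H](CC/C(C)=C/C(=O)OC)[C@@]2(C)C(O)CCC(C)(C)[C@@H]12 | intermediate
7 | methyl (13E)-1-(imidazol-1-ylthiocarbonyloxy)-5β-H,9β-H-labda-7,13-dien-15-oate | C1C=C(C)[C@@H](CC/C(C)=C/C(=O)OC)[C@@]2(C)C(OC(=S)n3ccnc3)CCC(C)(C)[C@@H]12 | intermediate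
8 | methyl (13E)-5β-H,9β-H-labda-7,13-dien-15-oate | C1C=C(C)[C@@H](CC/C(C)=C/C(=O)OC)[C@@]2(C)CCCC(C)(C)[C@@H]12 | intermediate
9 | methyl (13E)-6-oxo-5β-H,9β-H-labda-7,13-dien-15-oate (cis-fused enone) | O=C1C=C(C)[C@@H](CC/C(C)=C/C(=O)OC)[C@@]2(C)CCCC(C)(C)[C@@H]12 | intermediate
10 | (13E)-6-oxo-9β-H-labda-7,13-dien-15-oic acid (trans-fused, 5α-H; C9 drawn as formed in step 3) | O=C1C=C(C)[C@@H](CC/C(C)=C/C(=O)O)[C@@]2(C)CCCC(C)(C)[C@H]12 | intermediate
11 | tert-butyldimethylsilyl (13E)-6-(tert-butyldimethylsilyloxy)labda-6,8,13-trien-15-oate | CC(C)(C)[Si](C)(C)OC1=CC(C)=C(CC/C(C)=C/C(=O)O[Si](C)(C)C(C)(C)C)[C@@]2(C)CCCC(C)(C)[C@H]12 | intermediate (not isolated)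
12 | (13E)-7α-hydroxy-6-oxolabda-8,13-dien-15-oic acid | O=C1[C@@H](O)C(C)=C(CC/C(C)=C/C(=O)O)[C@@]2(C)CCCC(C)(C)[C@H]12 | intermediate
13 | (13E)-7α-(3-methylbutanoyloxy)-6-oxolabda-8,13-dien-15-oic 3-methylbutanoic anhydride | O=C1[C@@H](OC(=O)CC(C)C)C(C)=C(CC/C(C)=C/C(=O)OC(=O)CC(C)C)[C@@]2(C)CCCC(C)(C)[C@H]12 | intermediate (not isolated)
14 | (13E)-7α-(3-methylbutanoyloxy)-6-oxolabda-8,13-dien-15-oic acid | O=C1[C@@H](OC(=O)CC(C)C)C(C)=C(CC/C(C)=C/C(=O)O)[C@@]2(C)CCCC(C)(C)[C@H]12 | intermediate
15 | (13E)-6β-hydroxy-7α-(3-methylbutanoyloxy)labda-8,13-dien-15-oic acid | O[C@@H]1[C@@H](OC(=O)CC(C)C)C(C)=C(CC/C(C)=C/C(=O)O)[C@@]2(C)CCCC(C)(C)[C@H]12 | intermediate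
16 | (13E)-6β-acetoxy-7α-(3-methylbutanoyloxy)labda-8,13-dien-15-oic acetic anhydride | CC(=O)O[C@@H]1[C@@H](OC(=O)CC(C)C)C(C)=C(CC/C(C)=C/C(=O)OC(C)=O)[C@@]2(C)CCCC(C)(C)[C@H]12 | intermediate (not isolated)
17 | (13E)-6β-acetoxy-7α-(3-methylbutanoyloxy)labda-8,13-dien-15-oic acid | CC(=O)O[C@@H]1[C@@H](OC(=O)CC(C)C)C(C)=C(CC/C(C)=C/C(=O)O)[C@@]2(C)CCCC(C)(C)[C@H]12 | target

Total step count: 12. Longest linear sequence: 12 steps (1 to 17; 4 is bought and enters at step 3).

Steps most likely to fail

Step 3 (cycloaddition). The addition to the doubly hindered C5=C10 bond (C5 neopentyl, C10 fully substituted) may be slow, and the catalyst, which the ester of 3 can also bind, may not discriminate the two faces well enough. The fallback sets out from 3 and 4 and comes back at 6. The cycloaddition is run without asymmetric induction under the stronger mixed Lewis acid AlBr3/AlMe3 (toluene/CH2Cl2, −5 °C), which gives 5 together with its mirror image, ent-5 F1. The racemic ketone is then resolved at the centre that has to be reduced anyway: an enantiomer-selective ketoreductase (alcohol dehydrogenase class, NADPH recycled with isopropanol, buffer/DMSO, 30 °C) reduces only 5 to alcohol 6 (one C1 epimer), while F1 stays a ketone and is separated.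

Step 9 (dienol ether and α-hydroxylation). Silylation may remove a C17 proton instead of H9 and give the exocyclic dienol ether, osmylation may occur at the far end of the diene, and the α-ketol may tautomerise to the conjugated 6-hydroxy-7-ketone in the aqueous amine medium. The fallback sets out from 10 and comes back at 12. Instead of a silyl dienol ether and osmylation, 10 is converted with KH (THF, 0 °C, equilibrating) into the thermodynamic dipotassium carboxylate dienolate F2, which is hydroxylated at −78 °C with 2-(phenylsulfonyl)-3-phenyloxaziridine. Metal dienolates take up this electrophilic oxidant at the α-carbon (C7), here from the less hindered α face, and acidic work-up (aq. HCl) gives 12 without any aqueous amine.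

Step 8 (ring-fusion equilibration). The equilibrium between the cis- and trans-fused 7-en-6-ones may not lie far enough on the trans side, because the flattened ring B and the C4 methyl groups reduce the usual preference. The fallback sets out from 9 and comes back at 10, and replaces thermodynamic by kinetic control. Saponification as in step 8 gives the acid as a mixture that contains the cis-fused acid F3. The whole mixture is converted with LiN(i-Pr)2 (3.2 equiv, THF, −78 °C) into the dilithium carboxylate cross-conjugated (C5=C6) enolate F4, and this is protonated at −78 °C with acetic acid from the α face, opposite the C10 and 4β methyl groups, to give 10.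

Further compounds
F1 | step 3 | ent-5, methyl (13E)-1-oxo-labda-7,13-dien-15-oate of mirror-image configuration at C5, C9 and C10 | C1C=C(C)[C@H](CC/C(C)=C/C(=O)OC)[C@]2(C)C(=O)CCC(C)(C)[C@H]12
F2 | step 9 | dipotassium salt of (13E)-6-oxidolabda-6,8,13-trien-15-oate (carboxylate dienolate of 10) | [K+].[K+].[O-]C1=CC(C)=C(CC/C(C)=C/C([O-])=O)[C@@]2(C)CCCC(C)(C)[C@H]12
F3 | step 8 | (13E)-6-oxo-5β-H,9β-H-labda-7,13-dien-15-oic acid (cis-fused acid) | O=C1C=C(C)[C@@H](CC/C(C)=C/C(=O)O)[C@@]2(C)CCCC(C)(C)[C@@H]12
F4 | step 8 | dilithium salt of (13E)-6-oxido-9β-H-labda-5,7,13-trien-15-oate (carboxylate C5=C6 enolate) | [Li+].[Li+].[O-]C1=C2C(C)(C)CCC[C@]2(C)[C@H](CC/C(C)=C/C([O-])=O)C(C)=C1
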